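All constants stand for no real mixture; the rest is arithmetic.

The process chemist opened the short meeting by tabling the steps, the four set-ups and the questions.

    2 initiating radical → ended chains (k1 = 4.9 × 10⁸ M⁻¹ s⁻¹)
    initiator → 2 initiating radical (k2 = 0.00569 s⁻¹)
    substrate + initiating radical → chain carrier (k3 = 15300 M⁻¹ s⁻¹)
    reagent + chain carrier → target + initiating radical (k4 = 47600 M⁻¹ s⁻¹)
    substrate → decomposition product (k5 = 1.17 × 10⁻⁵ s⁻¹)

in all of them: substrate 0.050 M; initiator 1.2 mM

|  | reagent | remark | time |
|---|---|---|---|
| Monday's | 0.0500 M | one stirred flow tank at steady state, fed with the mixture as stated, mean residence time 120 min |  |
| Tuesday's | 0.0500 M (fed, over 12.0 min) | all but reagent at the start; reagent goes in evenly over 12.0 min, the run ends at 12 min | 12 min |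
| Thursday's | 0.0500 M | a single well-mixed tank run continuously and read at steady state, 12 min in it on average |  |
| Friday's | 0.0500 M | everything together in a closed stirred flask, run for 12 min | 12 min |

- two of one species on the left: rate k times its square, two consumed each time
- the stated concentrations are those of everything mixed, before any reaction; amounts are the same in each set-up
- the feed brings no volume worth counting
- run time (Tuesday's): 12 min

1. the set-up with the highest amount of target at the outlet or at the end, in percent of the substrate put in ("none" if the first two lie within 2 percentage points) (Monday's / Tuesday's / Thursday's / Friday's / none)
2. amount of target at the outlet or at the end, in percent of the substrate put in, Monday's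
3. amount of target at the outlet or at the end, in percent of the substrate put in, Tuesday's
4. amount of target at the outlet or at the end, in percent of the substrate put in, Thursday's
5. amount of target at the outlet or at the end, in percent of the substrate put in, Friday's

She argued that the concentration to find was that of the initiating radical, written r, since substrate is lost through the chain at a rate proportional to r and the reagent step hands a radical back. Radicals are made from initiator and end in pairs, so at balance r squared equals the initiator constant times the initiator concentration, divided by the termination constant. At the charged initiator level this gives 1.18 × 10⁻⁷ M. The analyst asked whether r could follow a falling initiator, and she replied that a radical's first half-life by termination alone, 0.00864 s, is shorter than the initiator's 2.0 min by its own step alone. That level times the constant of the substrate step is 0.108 min⁻¹, and she named it the chain constant K, the pseudo-first-order constant of substrate loss at the charged initiator level. While that balance holds, the chain's rate of substrate loss is first order in substrate and follows the square root of the initiator.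

The analyst took Friday's flask. There K decays exponentially with a time constant of 5.86 min, and 87.1 % of that decay is complete in 12 min. Multiplying these by K gives a dimensionless dose of 0.553. The share of substrate left is the exponential of minus the dose, and with decomposition set aside the rest counts as target, so the analyst expected about 42.5 % target in Friday's flask.

The engineer took the tanks, with residence time τ. Steady initiator is the feed level divided by one plus the initiator constant times τ, so K is divided by the root of that sum. The dose is this reduced K times τ, and the target share is the dose over one plus the dose plus the decomposition constant times τ. He reckoned 36.4 % for Thursday's tank and 64.9 % for Monday's tank.

The chemist then objected that Tuesday's feed of 0.00417 M min⁻¹ is slower than the starting demand of 0.00542 M min⁻¹. Chain carrier waits for reagent there, so the balance for r does not describe the start, and the meeting gave Tuesday's no figure.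

The forecast put Monday's first, with 64.9 %, 42.2 %, 36.4 % and 42.4 % for Monday's, Tuesday's, Thursday's and Friday's, reasoning that “the 120 min tank wins because its long residence time outweighs its low radical level”.

The simulation gives 64.9 %, 42.4 %, 36.4 % and 42.4 % in that order, with Monday's highest.

Reduced by the engineer's root, the chain constant K is 0.0167 min⁻¹ in Monday's tank, lower than the 0.0480 min⁻¹ in Thursday's tank, while Monday's tank holds the mixture on average ten times as long. Multiplied out, the dose in Monday's tank is 2.01 against 0.576 in Thursday's tank, larger by a factor of 3.49, and the two tanks read 64.9 % and 36.4 %.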